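Its constants come from no measurement; what happens was integrated by code.

The target was what I wanted from this flask, and it is a thing that has to get away: once made in the reaction phase it either crosses into the second phase or decomposes, so I ran the flask forward with that fork in view.

    reagent in the reaction phase ⇌ reagent in the second phase, rate k1*([reagent in the reaction phase] - [reagent in the second phase]/K1) per volume of the first phase (K1 = 1.2, k1 = 0.074 /s)
    starting material + reagent in the reaction phase → target (k2 = 0.45 /M/s)
    target ⇌ product in the second phase, rate k3*([target] - [product in the second phase]/K3) per volume of the first phase (K3 = 5.6, k3 = 0.051 /s)
    target → decomposed product (k4 = 0.069 /s)
    2 reagent in the reaction phase → self-condensation product (k5 = 0.25 /M/s)
    starting material + protic impurity → quenched substrate (k6 = 1.3 /M/s)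

starting material 0.22 M; reagent in the second phase 0.700 equiv; protic impurity 0.0440 M; time 40 s; volume of the second phase over the first 0.50

- target is meant together with its product in the second phase
- two of one species on the left: rate k times its square, two consumed each time
- in the second phase: reagent in the second phase, product in the second phase; everything else is in the first
- charges count per volume of the first phase; a concentration in a rate is the amount of a species over the volume of its own phase; every rate counts per litre of the first phase
- run time (flask): 40 s

- how much target and product in the second phase together there is at 40 s, in percent of the starting material charged
- the change that raises the amount of target and product in the second phase together at 40 s, in percent of the starting material charged most ("none" if none brings more than 2 percentage points) (zeta / alpha / theta / none)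
- amount of target and product in the second phase together at 40 s, in percent of the starting material charged, after zeta

- zeta: doubling the amount of reagent in the second phase, all else as stated
- alpha: doubling the transfer coefficient of step 1, all else as stated
- theta: doubling the transfer coefficient of step 3, all else as stated

In the first instants I saw two things begin together. The protic impurity stood at 20.0% of the starting material and took it with a half-life of 12 s at the charged amounts, shorter than the run, while the reagent had to cross into the reaction phase before it could couple. Once there it had a half-life of 7.0 s by coupling as charged. The reagent was the limiting reagent, since its cap of 70.0% on the target lay below the 80.0% of starting material the impurity left.

In the middle of the run the fork began to matter, because the half-life of reaction-phase target by decomposition, 10 s, is short against the run. While [product in the second phase] is small, [target] has two first-order exits, 0.051 /s across and 0.069 /s to decomposition, and the ratio of the two does not depend on how much target stands. So I took the escape share, the part of the target leaving the reaction phase that crosses rather than decomposes, as k3 over the sum of the two exits: 42.5%.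

Towards the end I expected back-flow to wear this share down. Multiplying the share by the cap gave me 29.8%, an estimate and no bound, of the product in the second phase for reagent fully coupled and target fully gone from the reaction phase, and I committed to target and product in the second phase together lying below that at the asked time, without ranking the changes.

The forecast gave 15%, lower than my estimate, chose zeta and put the result of that change at 24%, on the ground that “Doubling the reagent should help most because it raises the amount of target formed”.

The flask gave 17.8%, with zeta the best change at 7.6 percentage points, reaching 25.3%. In this flask the answer had moved by 5 points at 0.440 equiv and at 1.09 equiv of reagent in the second phase. In the same flask, product in the second phase over that plus decomposed product read 42.0% at 4.00 s, beside the escape share of 42.5%, and 34.9% at 40.0 s. The neighbour flask with 0.055 M of starting material gave 6.39%, and there the same ratio read 35.2% at 40.0 s.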